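Ring B is disconnected at C7=C8 and C9–C10, which splits the ent-labdane into a ring A dialdehyde and one enal holding C8, C9, C17 and the whole side chain. The key step exploits two features of ring B. The methyl-bearing quaternary C10 at the ring A/B fusion is a latent tertiary radical (hydrogen-atom transfer to a C1=C10 alkene), and C7=C8 is a latent aldol site. Giese addition of C10 to C9 leaves an enolate at C8 that closes on the C7 aldehyde, so ring B, C9 and C10 arise in one operation. The precursor is a monocyclic cyclohexene whose C3–C5 triad comes from one enantioselective Diels–Alder reaction; formyl C17 is later reduced to methyl.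

Key step: step 8

Remark: labdane numbering is used (C1–C10 decalin, C11–C16 side chain, C17 on C8, C18 = methyl and C19 = CH2OH on C4, C20 on C10). The SMILES is read as (3S,4R,5S,9R,10S), a trans-decalin with axial 3-OAc, axial C19, axial C20 and an equatorial C9 side chain.

Step 1
Reactants: 1 pent-3-yn-1-ol
Product: 2 triethyl(pent-3-yn-1-yloxy)silane
Conditions: TESCl, imidazole, CH2Cl2, 0 °C to rt
Reagents that add atoms: chlorotriethylsilane, CC[Si](Cl)(CC)CC
Why: Routine silyl ether formation on a primary alcohol; the triethylsilyl ether is chosen because step 5 can oxidise it straight to the aldehyde.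

Step 2
Reactants: 2 triethyl(pent-3-yn-1-yloxy)silane
Product: 5 (E)-triethyl[(4-methylhexa-3,5-dien-1-yl)oxy]silane, via alkenylzirconocene chloride 3 (not isolated), via alkenylzinc chloride 4 (not isolated)
Conditions: Cp2Zr(H)Cl (slight excess), THF, rt to 40 °C; then ZnCl2, Pd(PPh3)4 (cat.), vinyl bromide, THF, rt
Reagents that add atoms: vinyl bromide, C=CBr
Why: Syn hydrozirconation settles after equilibration with zirconium on the less hindered methyl-bearing alkyne carbon, and the zinc-assisted Negishi coupling at zerovalent palladium proceeds with retention, so the future C5=C10 alkene is E.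

Step 3
Reactants: 6 (E)-3-ethoxy-2-methylprop-2-enal
Product: 8 (E)-2-methyl-3-oxoprop-1-en-1-yl acetate (3-acetoxy-2-methylacrolein), via sodium enolate 7 (not isolated)
Conditions: NaOH, H2O, 60 °C, evaporation to dryness; then AcCl, Et2O, 0 °C
Reagents that add atoms: sodium hydroxide, [Na+].[OH-]; acetyl chloride, CC(=O)Cl
Why: Addition–elimination of hydroxide on the vinylogous ester gives the methylmalonaldehyde enolate, which is O-acylated (enol ester formation) to the more stable E enol acetate with OAc trans to CHO.

Step 4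
Reactants: 5 (E)-triethyl[(4-methylhexa-3,5-dien-1-yl)oxy]silane; 8 (E)-3-acetoxy-2-methylacrolein
Product: 9 (1S,5S,6S)-6-formyl-4,6-dimethyl-5-[2-(triethylsilyloxy)ethyl]cyclohex-3-en-1-yl acetate (labdane C3 S, C4 S, C5 S)
Conditions: (R)-3,3-diphenyl-1-(o-tolyl)tetrahydro-1H,3H-pyrrolo[1,2-c][1,3,2]oxazaborole (20 mol %), HN(SO2CF3)2 (18 mol %), CH2Cl2, −78 to −40 °C
Reagents that add atoms: none
Why: Enantioselective Diels–Alder reaction of a 2-substituted enal under cationic oxazaborolidine catalysis: the β-carbon C3 bonds to the unsubstituted diene terminus C2 as with other 1,2-dialkyl dienes, the E dienophile fixes OAc trans to CHO, the endo formyl group ends cis to the C5 arm, and the (R)-catalyst (formyl C–H···O contact, s-trans enal stacked on one phenyl group) leaves the Si face of C4 open, which sets all three centres.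

Step 5
Reactants: 9 Diels–Alder adduct
Product: 11 (1S,5S,6S)-6-formyl-4,6-dimethyl-5-(2-oxoethyl)cyclohex-3-en-1-yl acetate, via alkoxysulfonium chloride 10 (not isolated)
Conditions: (COCl)2, DMSO, CH2Cl2, −78 to −35 °C; then Et3N, −78 °C to rt
Reagents that add atoms: none
Why: Swern oxidation applied directly to a primary triethylsilyl ether exchanges silicon for sulfur, so no free C7 alcohol appears that could form a lactol with the cis C19 aldehyde and be over-oxidised to a lactone.

Step 6
Reactants: 12 hex-5-en-2-one
Product: 13 tert-butyl (2E)-3-methylhepta-2,6-dienoate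
Conditions: tert-butyl diethylphosphonoacetate, NaH, THF, 0 °C to rt; chromatographic removal of the Z isomer
Reagents that add atoms: tert-butyl diethylphosphonoacetate, CCOP(=O)(CC(=O)OC(C)(C)C)OCC
Why: Horner–Wadsworth–Emmons olefination of a methyl ketone places the longer chain trans to the ester, which gives the E C13=C14 alkene of the target.

Step 7
Reactants: 13 tert-butyl (2E)-3-methylhepta-2,6-dienoate
Product: 14 tert-butyl (2E,6E)-3-methyl-8-oxoocta-2,6-dienoate
Conditions: crotonaldehyde (excess), second-generation Hoveyda–Grubbs catalyst RuCl2(H2IMes)(=CH-C6H4-2-OiPr) (cat.), CH2Cl2, 40 °C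
Reagents that add atoms: (E)-crotonaldehyde, C/C=C/C=O
Why: Olefin cross metathesis of the terminal alkene with an enal partner gives the E enal, and the trisubstituted electron-poor enoate does not take part.

Step 8
Reactants: 11 ring A dialdehyde; 14 enal acceptor (excess)
Product: 16 tert-butyl 3-acetoxy-7-hydroxy-17,19-dioxo-ent-labd-13E-en-15-oate (trans-decalin; 7-OH, 8-CHO and C9 chain equatorial, drawn for the expected C7/C8 isomer), via iron enolate 15 (not isolated)
Conditions: Fe(acac)3 (20 mol %), PhSiH2(OiPr), ClCH2CH2Cl/HOCH2CH2OH, 0 °C to rt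
Reagents that add atoms: none
Why: An iron hydride made from Fe(acac)3 and the silane transfers a hydrogen atom to C1 of the only electron-neutral alkene of 11, the tertiary C10 radical adds to C9 of 14 (Giese addition), divalent iron reduces the α-formyl radical to the C8 enolate 15, and this closes on the C7 aldehyde. The closest known reaction type is the hydrogen-atom-transfer-initiated radical–polar crossover annulation of a γ,δ-unsaturated aldehyde with an α,β-unsaturated carbonyl compound (reductive olefin coupling followed by aldol). Ring B closes in the 6-(enolexo)-exo-trig mode through a chair. C10 is controlled by ring A, because the face syn to the C5 arm is also covered by the axial C19 formyl group, so C9 enters anti and C20 becomes axial (trans-decalin); C9 is controlled by the staggered addition geometry in which H9 lies between C1 and C5 and the slim sp2 arm C8 takes the crowded sector next to C6, which puts the side chain equatorial; C7 and C8 follow from a Zimmerman–Traxler chair of the E enolate and are erased in step 9. The step needs regiocontrol among three aldehydes: only C8 ever becomes an enolate because it is born from the radical, and the C19 formyl group is trans to C9 across ring A and cannot be reached. The hindered, electron-poor C13=C14 enoate should not compete as hydrogen-atom or radical acceptor, and the excess of 14 serves to outrun reduction of the C10 radical.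

Step 9
Reactants: 16 aldol
Product: 18 tert-butyl 3-acetoxy-17,19-dioxo-ent-labda-7,13E-dien-15-oate, via C7 mesylate 17 (not isolated)
Conditions: MsCl, Et3N, CH2Cl2, 0 °C to rt
Reagents that add atoms: none
Why: Mesylation and E1cB elimination through the C8 formyl enolate give the conjugated C7=C8 enal whatever the C7/C8 configuration, while C9 is not acidic and the C19 aldehyde has no α-hydrogen.

Step 10
Reactants: 18 enal
Product: 19 tert-butyl 3-acetoxy-17,19-dihydroxy-ent-labda-7,13E-dien-15-oate
Conditions: NaBH4, CeCl3·7H2O, MeOH, −20 to 0 °C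
Reagents that add atoms: none
Why: Luche reduction gives 1,2-reduction of the enal and also reduces the neopentyl C19 aldehyde while the esters survive, and in the rigid trans-decalin the axial 3-OAc and the axial C19 arm are antiperiplanar, so acetyl migration is blocked.

Step 11
Reactants: 19 diol
Product: 21 tert-butyl 3-acetoxy-19-hydroxy-ent-labda-7,13E-dien-15-oate, via allylic bromide 20 (not isolated)
Conditions: NBS, Me2S, CH2Cl2, −20 to 0 °C; then NaBH4, DMSO, 0 °C to rt
Reagents that add atoms: none
Why: Corey–Kim halogenation converts only the allylic alcohol into its bromide (the neopentyl C19 alkoxysulfonium ion cannot be displaced and returns to the alcohol), and borohydride in DMSO then displaces the primary bromide by SN2 at C17, which leaves C7=C8 in place.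

Step 12
Reactants: 21 tert-butyl ester
Product: 23 (3S,4R,5S,9R,10S)-3-acetoxy-19-hydroxylabda-7,13E-dien-15-oic acid (target), via bis(trimethylsilyl) derivative 22 (not isolated)
Conditions: TMSOTf, 2,6-lutidine, CH2Cl2, 0 °C; then aqueous citric acid, THF, rt
Reagents that add atoms: none
Why: Silyl triflate-mediated tert-butyl ester cleavage under lutidine buffering (loss of isobutene) avoids free strong acid that could move the C7=C8 alkene, and mild aqueous acid then hydrolyses the silyl ester and the C19 silyl ether without touching the acetate.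

Compound list
1 | pent-3-yn-1-ol | CC#CCCO | starting material
2 | triethyl(pent-3-yn-1-yloxy)silane | CC#CCCO[Si](CC)(CC)CC | intermediate
3 | (E)-alkenylzirconocene chloride, Zr on the methyl-bearing carbon | C/C(=C\CCO[Si](CC)(CC)CC)[Zr](Cl)(C1C=CC=C1)C1C=CC=C1 | intermediate
4 | (E)-alkenylzinc chloride | C/C(=C\CCO[Si](CC)(CC)CC)[Zn]Cl | intermediate
5 | (E)-triethyl[(4-methylhexa-3,5-dien-1-yl)oxy]silane | C=C/C(C)=C/CCO[Si](CC)(CC)CC | intermediate
6 | (E)-3-ethoxy-2-methylprop-2-enal | CCO/C=C(\C)C=O | starting material
7 | sodium (E)-2-methyl-3-oxoprop-1-en-1-olate | [Na+].[O-]/C=C(\C)C=O | intermediate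
8 | (E)-2-methyl-3-oxoprop-1-en-1-yl acetate | CC(=O)O/C=C(\C)C=O | intermediate
9 | (1S,5S,6S)-6-formyl-4,6-dimethyl-5-[2-(triethylsilyloxy)ethyl]cyclohex-3-en-1-yl acetate | CC(=O)O[C@H]1CC=C(C)[C@H](CCO[Si](CC)(CC)CC)[C@]1(C)C=O | intermediate
10 | C7 alkoxydimethylsulfonium chloride of 9 | CC(=O)O[C@H]1CC=C(C)[C@H](CCO[S+](C)C)[C@]1(C)C=O.[Cl-] | intermediate
11 | (1S,5S,6S)-6-formyl-4,6-dimethyl-5-(2-oxoethyl)cyclohex-3-en-1-yl acetate | CC(=O)O[C@H]1CC=C(C)[C@H](CC=O)[C@]1(C)C=O | intermediate
12 | hex-5-en-2-one | C=CCCC(C)=O | starting material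
13 | tert-butyl (2E)-3-methylhepta-2,6-dienoate | C=CCC/C(C)=C/C(=O)OC(C)(C)C | intermediate
14 | tert-butyl (2E,6E)-3-methyl-8-oxoocta-2,6-dienoate | O=C/C=C/CC/C(C)=C/C(=O)OC(C)(C)C | intermediate
15 | C8 enolate of the Giese adduct (iron-bound, drawn as the anion) | CC(=O)O[C@H]1CC[C@@](C)([C@H](CC/C(C)=C/C(=O)OC(C)(C)C)/C=C/[O-])[C@H](CC=O)[C@]1(C)C=O | intermediate
16 | tert-butyl 3-acetoxy-7-hydroxy-17,19-dioxo-ent-labd-13E-en-15-oate | CC(=O)O[C@H]1CC[C@]2(C)[C@H](C[C@@H](O)[C@H](C=O)[C@H]2CC/C(C)=C/C(=O)OC(C)(C)C)[C@]1(C)C=O | intermediate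
17 | C7 mesylate of 16 | CC(=O)O[C@H]1CC[C@]2(C)[C@H](C[C@@H](OS(C)(=O)=O)[C@H](C=O)[C@H]2CC/C(C)=C/C(=O)OC(C)(C)C)[C@]1(C)C=O | intermediate
18 | tert-butyl 3-acetoxy-17,19-dioxo-ent-labda-7,13E-dien-15-oate | CC(=O)O[C@H]1CC[C@]2(C)[C@H](CC=C(C=O)[C@H]2CC/C(C)=C/C(=O)OC(C)(C)C)[C@]1(C)C=O | intermediate
19 | tert-butyl 3-acetoxy-17,19-dihydroxy-ent-labda-7,13E-dien-15-oate | CC(=O)O[C@H]1CC[C@]2(C)[C@H](CC=C(CO)[C@H]2CC/C(C)=C/C(=O)OC(C)(C)C)[C@]1(C)CO | intermediate
20 | tert-butyl 3-acetoxy-17-bromo-19-hydroxy-ent-labda-7,13E-dien-15-oate | CC(=O)O[C@H]1CC[C@]2(C)[C@H](CC=C(CBr)[C@H]2CC/C(C)=C/C(=O)OC(C)(C)C)[C@]1(C)CO | intermediate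
21 | tert-butyl 3-acetoxy-19-hydroxy-ent-labda-7,13E-dien-15-oate | CC(=O)O[C@H]1CC[C@]2(C)[C@H](CC=C(C)[C@H]2CC/C(C)=C/C(=O)OC(C)(C)C)[C@]1(C)CO | intermediate
22 | trimethylsilyl ester and C19 trimethylsilyl ether of the target | CC(=O)O[C@H]1CC[C@]2(C)[C@H](CC=C(C)[C@H]2CC/C(C)=C/C(=O)O[Si](C)(C)C)[C@]1(C)CO[Si](C)(C)C | intermediate
23 | (3S,4R,5S,9R,10S)-3-acetoxy-19-hydroxylabda-7,13E-dien-15-oic acid | CC(=O)O[C@H]1CC[C@]2(C)[C@H](CC=C(C)[C@H]2CC/C(C)=C/C(=O)O)[C@]1(C)CO | target

Total step count: 12. Longest linear sequence: 9 steps (1, 2, 4, 5, 8, 9, 10, 11, 12).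

Steps most likely to fail

Step 8.
- What may go wrong: reduction of the C10 radical before it finds the β-substituted acceptor, protonation of the C8 enolate before ring closure, and weak facial discrimination at C9.
- Fallback: it sets out from 11 (with 14), comes back at 18, and separates the two bond formations.
- The unhindered C7 aldehyde of 11 is masked selectively (HC(OMe)3, PPTS, MeOH, 0 °C; the neopentyl C19 aldehyde stays free) as the C7 dimethyl acetal F1.
- A plain reductive olefin coupling of the C7 dimethyl acetal with 14 (Fe(acac)3, PhSiH3, EtOH, 60 °C), in which the enolate is simply protonated, should give the seco aldehyde F2. Any C9 epimer is removed here.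
- Soft enolisation of its only enolisable aldehyde (TMSOTf, iPr2NEt, CH2Cl2, −78 °C, cold enough to spare the tert-butyl ester) gives the silyl enol ether F3.
- This closes in the same flask on the oxocarbenium ion from the acetal (Mukaiyama aldol type) to the 7-methoxy aldehyde F4. DBU in CH2Cl2 then eliminates methanol to 18.

Step 4.
- What may go wrong: sluggish cycloaddition of the push–pull dienophile, binding of the catalyst to the acetate carbonyl, and erosion of regio- or enantiofacial control.
- Fallback: it sets out from 5 and 8, comes back at 9, and replaces asymmetric catalysis by a racemic cycloaddition with resolution.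
- A stronger achiral Lewis acid (EtAlCl2, CH2Cl2, −78 to −20 °C) should give the racemic endo adduct F5.
- The racemate is separated by preparative supercritical-fluid chromatography on a polysaccharide chiral phase. The (1S,5S,6S) enantiomer is 9.

Step 11.
- What may go wrong: hydride delivery in the SN2′ sense with migration of the alkene to the exocyclic position, and partial reaction at the C19 alcohol.
- Fallback: it sets out from 19, comes back at 21, and goes through a π-allyl complex.
- The less hindered allylic alcohol is acetylated selectively (Ac2O, one equivalent, pyridine, −20 °C) to the C17 acetate F6.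
- Pd(PPh3)4 (cat.) and NaBH4 in THF then deliver hydride from outside to the less hindered C17 terminus of the allyl complex of divalent palladium. The non-allylic 3-acetate is inert.

Further compounds
F1 | step 8 | C7 dimethyl acetal of 11 | CC(=O)O[C@H]1CC=C(C)[C@H](CC(OC)OC)[C@]1(C)C=O
F2 | step 8 | seco aldehyde (C9–C10 formed, C8 protonated, C7 acetal) | CC(=O)O[C@H]1CC[C@@](C)([C@H](CC/C(C)=C/C(=O)OC(C)(C)C)CC=O)[C@H](CC(OC)OC)[C@]1(C)C=O
F3 | step 8 | C17 trimethylsilyl enol ether of F2 | CC(=O)O[C@H]1CC[C@@](C)([C@H](CC/C(C)=C/C(=O)OC(C)(C)C)/C=C\O[Si](C)(C)C)[C@H](CC(OC)OC)[C@]1(C)C=O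
F4 | step 8 | tert-butyl 3-acetoxy-7-methoxy-17,19-dioxo-ent-labd-13E-en-15-oate | CC(=O)O[C@H]1CC[C@]2(C)[C@H](C[C@@H](OC)[C@H](C=O)[C@H]2CC/C(C)=C/C(=O)OC(C)(C)C)[C@]1(C)C=O
F5 | step 4 | racemic endo adduct (9 and its enantiomer) | CC(=O)O[C@H]1CC=C(C)[C@H](CCO[Si](CC)(CC)CC)[C@]1(C)C=O.CC(=O)O[C@@H]1CC=C(C)[C@@H](CCO[Si](CC)(CC)CC)[C@@]1(C)C=O
F6 | step 11 | tert-butyl 3,17-diacetoxy-19-hydroxy-ent-labda-7,13E-dien-15-oate | CC(=O)O[C@H]1CC[C@]2(C)[C@H](CC=C(COC(C)=O)[C@H]2CC/C(C)=C/C(=O)OC(C)(C)C)[C@]1(C)CO
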